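**Retrosynthetic overview**
1. The target is a (3R)-isoflavanone. Its three phenols are unmasked last from a tris-silyl ether, and the C5' geranyl chain is traced back to a C5' aryl bromide and geranyltributylstannane (Stille coupling).
2. The strategy rests on one feature of ring C: C2 is a bare CH2 bound to O1, and it sits next to the C3 stereocentre, which carries ring B and is alpha to the C4 ketone. The C2–C3 bond is therefore cut back to the methyl group of a ring A aryl methyl ether and a carbene at C3, that is, to an alpha-aryl alpha-diazo ketone.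
3. The diazo ketone comes from the benzyl aryl ketone by diazo transfer. The ketone comes from the ring A aryllithium (from 4-bromo-3-methoxyphenol) and the N-methoxy-N-methyl amide of ring B (from 2,4-dihydroxyphenylacetic acid).
4. Ring order: rings A and B are bought. Ring C is the only ring made, in the carbene insertion, together with C3.

Key step: step 8

Remark: TBS = tert-butyldimethylsilyl throughout.
Assumption: Rh2(S-PTTL)4 is taken to give the 3R product. The sense of induction for this substrate class is not established, so if the 3S isomer should predominate, the mirror-image catalyst Rh2(R-PTTL)4 is used with nothing else changed.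

**Route**

Step 1
Reactants: 1 2,4-dihydroxyphenylacetic acid
Product: 2 methyl 2-(2,4-dihydroxyphenyl)acetate
Conditions: MeOH, cat. H2SO4, reflux
Reagents that add atoms: methanol, CO
Why: Fischer esterification; methanol as solvent should drive the equilibrium to the ester and reopen any benzofuranone lactone formed from the ortho-hydroxy acid.

Step 2
Reactants: 2 methyl 2-(2,4-dihydroxyphenyl)acetate
Product: 3 methyl 2-[2,4-bis(TBS-oxy)phenyl]acetate
Conditions: TBSCl (2.4 equiv), imidazole, DMF, rt
Reagents that add atoms: tert-butyldimethylsilyl chloride, CC(C)(C)[Si](C)(C)Cl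
Why: Imidazole-promoted silyl ether formation should mask both phenols for the organometallic steps and leave the ring B oxygens without any alpha C–H bond.

Step 3
Reactants: 3 methyl 2-[2,4-bis(TBS-oxy)phenyl]acetate
Product: 4 methyl 2-[5-bromo-2,4-bis(TBS-oxy)phenyl]acetate
Conditions: NBS (1.05 equiv), MeCN, 0 °C to rt, dark
Reagents that add atoms: N-bromosuccinimide, O=C1CCC(=O)N1Br
Why: Electrophilic aromatic bromination; C5 is para to the C2 silyloxy group and ortho to the C4 one, while C3 is shut in between two bulky silyl ethers, so monobromination at C5 is expected.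

Step 4
Reactants: 4 methyl 2-[5-bromo-2,4-bis(TBS-oxy)phenyl]acetate
Product: 5 2-[5-bromo-2,4-bis(TBS-oxy)phenyl]-N-methoxy-N-methylacetamide
Conditions: MeNH(OMe)·HCl (1.5 equiv), i-PrMgCl (3 equiv), THF, −20 to 0 °C; aq NH4Cl
Reagents that add atoms: N,O-dimethylhydroxylamine hydrochloride, CNOC.Cl
Why: Ester aminolysis by the chloromagnesium amide formed in the flask; at this temperature i-PrMgCl should not exchange with the electron-rich aryl bromide and the aryl silyl ethers should be untouched.

Step 5
Reactants: 6 4-bromo-3-methoxyphenol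
Product: 7 (4-bromo-3-methoxyphenoxy)(tert-butyl)dimethylsilane
Conditions: TBSCl (1.2 equiv), imidazole, DMF, rt
Reagents that add atoms: tert-butyldimethylsilyl chloride, CC(C)(C)[Si](C)(C)Cl
Why: Standard imidazole-promoted silylation of a phenol, which removes the only acidic proton of the ring A piece.

Step 6
Reactants: 7 (4-bromo-3-methoxyphenoxy)(tert-butyl)dimethylsilane; 5 2-[5-bromo-2,4-bis(TBS-oxy)phenyl]-N-methoxy-N-methylacetamide
Product: 10 2-[5-bromo-2,4-bis(TBS-oxy)phenyl]-1-[4-(TBS-oxy)-2-methoxyphenyl]ethan-1-one, via aryllithium 8 (not isolated), via lithium hemiaminal adduct 9 (not isolated)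
Conditions: 7 (1.3 equiv), n-BuLi (1.25 equiv), THF, −78 °C; then 5, −78 to −40 °C; aq NH4Cl
Reagents that add atoms: none
Why: Bromine–lithium exchange followed by acyl substitution on an N-methoxy-N-methyl amide; the chelated tetrahedral adduct 9 should last until work-up so that one aryl group is added, and the slight deficit of n-BuLi and the low temperature should limit amide enolisation and exchange at the ring B bromide.

Step 7
Reactants: 10 2-[5-bromo-2,4-bis(TBS-oxy)phenyl]-1-[4-(TBS-oxy)-2-methoxyphenyl]ethan-1-one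
Product: 11 2-[5-bromo-2,4-bis(TBS-oxy)phenyl]-1-[4-(TBS-oxy)-2-methoxyphenyl]-2-diazoethan-1-one
Conditions: p-ABSA (1.5 equiv), DBU (2 equiv), dry MeCN, 0 °C to rt, dark
Reagents that add atoms: 4-acetamidobenzenesulfonyl azide (p-ABSA), CC(=O)Nc1ccc(cc1)S(=O)(=O)N=[N+]=[N-]
Why: Regitz diazo transfer; the methylene of a benzyl aryl ketone is acidic enough for DBU, and its enolate should attack the terminal nitrogen of the sulfonyl azide and shed the sulfonamide.

Step 8
Reactants: 11 2-[5-bromo-2,4-bis(TBS-oxy)phenyl]-1-[4-(TBS-oxy)-2-methoxyphenyl]-2-diazoethan-1-one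
Product: 12 (3R)-3-[5-bromo-2,4-bis(TBS-oxy)phenyl]-7-(TBS-oxy)chroman-4-one
Conditions: Rh2(S-PTTL)4 [dirhodium tetrakis(N-phthaloyl-(S)-tert-leucinate)] (1 mol %), toluene, 4 Å MS, 0 °C to rt, slow addition of 11 at high dilution
Reagents that add atoms: none
Why: Proposed new method: the catalyst takes N2 from 11 and leaves an electrophilic aryl/acyl rhodium carbene at C3, which draws hydride from a methoxy C–H bond and bonds to that carbon in one concerted, asynchronous step, the ether oxygen carrying the positive charge that builds up on carbon. The closest known reactions are chiral dirhodium carboxylate-catalysed insertions of alpha-diazo ketones into the O–CH2 bonds of ortho-alkoxy groups to give chroman-4-ones, insertions of aryldiazoacetates into ortho-methoxy C–H bonds to give dihydrobenzofurans, and cyclopentanone-forming insertions of alpha-aryl alpha-diazo ketones; none of them joins an aryl ketone carbene to a methyl C–H bond in the six-ring mode. Ring C closes in the 1,6 insertion mode, the carbene carbon C3 bonding to the methyl carbon that becomes C2, which gives the O1–C2–C3–C4–C4a–C8a ring. C3 is the only new stereocentre and is set by the catalyst: the phthalimido walls of the four tert-leucinate ligands should leave one face of the rhodium-bound carbene carbon open, and carbon and hydrogen are delivered to that face together. The step needs chemoselectivity for C–H insertion over attack on the methoxy oxygen followed by methyl migration; this is expected because the oxonium ylide can revert to the carbene and a methyl group migrates slowly. It also needs site selectivity, which the substrate secures because the methoxy group holds the only oxygen-activated C–H bonds, the ring B oxygens carry silicon with only unactivated primary C–H bonds, and the base-free medium should leave the acidic C3–H of 12 alone.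

Step 9
Reactants: 13 geranyl bromide, (2E)-1-bromo-3,7-dimethylocta-2,6-diene
Product: 14 geranyltributylstannane, tributyl[(2E)-3,7-dimethylocta-2,6-dien-1-yl]stannane
Conditions: Bu3SnH, LDA, THF, 0 °C; then 13, −78 °C
Reagents that add atoms: tributyltin hydride, CCCC[SnH](CCCC)CCCC
Why: SN2 displacement of the primary allylic bromide by tributylstannyllithium at the unhindered CH2 terminus, which should leave the 2E double bond untouched.

Step 10
Reactants: 12 (3R)-3-[5-bromo-2,4-bis(TBS-oxy)phenyl]-7-(TBS-oxy)chroman-4-one; 14 geranyltributylstannane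
Product: 15 (3R)-3-{2,4-bis(TBS-oxy)-5-[(2E)-3,7-dimethylocta-2,6-dien-1-yl]phenyl}-7-(TBS-oxy)chroman-4-one
Conditions: 14 (1.5 equiv), Pd(PPh3)4 (10 mol %), degassed toluene, 95 °C
Reagents that add atoms: none
Why: Stille coupling of an aryl bromide with an allylic stannane (oxidative addition to zerovalent palladium, transmetalation, reductive elimination at the primary allyl terminus), run without base or fluoride so that the C3–H and the silyl ethers should survive.

Step 11
Reactants: 15 (3R)-3-{2,4-bis(TBS-oxy)-5-[(2E)-3,7-dimethylocta-2,6-dien-1-yl]phenyl}-7-(TBS-oxy)chroman-4-one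
Product: 16 (3R)-3-{5-[(2E)-3,7-dimethylocta-2,6-dien-1-yl]-2,4-dihydroxyphenyl}-7-hydroxychroman-4-one (CNP0142504.1)
Conditions: HF·pyridine (excess), pyridine, THF, 0 °C to rt; pH 7 buffer work-up
Reagents that add atoms: none
Why: Fluoride-induced cleavage of the three aryl silyl ethers in a pyridine-buffered, weakly acidic medium that forms neither a phenoxide nor an enolate, so C3 should keep its configuration and the geranyl chain should not cyclise onto the neighbouring phenol.

**Compound list**
1 | 2,4-dihydroxyphenylacetic acid | O=C(O)Cc1ccc(O)cc1O | starting material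
2 | methyl 2-(2,4-dihydroxyphenyl)acetate | COC(=O)Cc1ccc(O)cc1O | intermediate
3 | methyl 2-[2,4-bis(tert-butyldimethylsilyloxy)phenyl]acetate | COC(=O)Cc1ccc(O[Si](C)(C)C(C)(C)C)cc1O[Si](C)(C)C(C)(C)C | intermediate
4 | methyl 2-[5-bromo-2,4-bis(tert-butyldimethylsilyloxy)phenyl]acetate | COC(=O)Cc1cc(Br)c(O[Si](C)(C)C(C)(C)C)cc1O[Si](C)(C)C(C)(C)C | intermediate
5 | 2-[5-bromo-2,4-bis(tert-butyldimethylsilyloxy)phenyl]-N-methoxy-N-methylacetamide | CON(C)C(=O)Cc1cc(Br)c(O[Si](C)(C)C(C)(C)C)cc1O[Si](C)(C)C(C)(C)C | intermediate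
6 | 4-bromo-3-methoxyphenol | COc1cc(O)ccc1Br | starting material
7 | (4-bromo-3-methoxyphenoxy)(tert-butyl)dimethylsilane | COc1cc(O[Si](C)(C)C(C)(C)C)ccc1Br | intermediate
8 | [4-(tert-butyldimethylsilyloxy)-2-methoxyphenyl]lithium | COc1cc(O[Si](C)(C)C(C)(C)C)ccc1[Li] | intermediate
9 | lithium 2-[5-bromo-2,4-bis(tert-butyldimethylsilyloxy)phenyl]-1-[4-(tert-butyldimethylsilyloxy)-2-methoxyphenyl]-1-[methoxy(methyl)amino]ethan-1-olate (racemic tetrahedral adduct) | COc1cc(O[Si](C)(C)C(C)(C)C)ccc1C(O[Li])(N(C)OC)Cc1cc(Br)c(O[Si](C)(C)C(C)(C)C)cc1O[Si](C)(C)C(C)(C)C | intermediate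
10 | 2-[5-bromo-2,4-bis(tert-butyldimethylsilyloxy)phenyl]-1-[4-(tert-butyldimethylsilyloxy)-2-methoxyphenyl]ethan-1-one | COc1cc(O[Si](C)(C)C(C)(C)C)ccc1C(=O)Cc1cc(Br)c(O[Si](C)(C)C(C)(C)C)cc1O[Si](C)(C)C(C)(C)C | intermediate
11 | 2-[5-bromo-2,4-bis(tert-butyldimethylsilyloxy)phenyl]-1-[4-(tert-butyldimethylsilyloxy)-2-methoxyphenyl]-2-diazoethan-1-one | COc1cc(O[Si](C)(C)C(C)(C)C)ccc1C(=O)C(=[N+]=[N-])c1cc(Br)c(O[Si](C)(C)C(C)(C)C)cc1O[Si](C)(C)C(C)(C)C | intermediate
12 | (3R)-3-[5-bromo-2,4-bis(tert-butyldimethylsilyloxy)phenyl]-7-(tert-butyldimethylsilyloxy)chroman-4-one | Brc1cc([C@@H]2COc3cc(O[Si](C)(C)C(C)(C)C)ccc3C2=O)c(O[Si](C)(C)C(C)(C)C)cc1O[Si](C)(C)C(C)(C)C | intermediate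
13 | geranyl bromide, (2E)-1-bromo-3,7-dimethylocta-2,6-diene | CC(C)=CCC/C(C)=C/CBr | starting material
14 | geranyltributylstannane, tributyl[(2E)-3,7-dimethylocta-2,6-dien-1-yl]stannane | CC(C)=CCC/C(C)=C/C[Sn](CCCC)(CCCC)CCCC | intermediate
15 | (3R)-3-{2,4-bis(tert-butyldimethylsilyloxy)-5-[(2E)-3,7-dimethylocta-2,6-dien-1-yl]phenyl}-7-(tert-butyldimethylsilyloxy)chroman-4-one | CC(C)=CCC/C(C)=C/Cc1cc([C@@H]2COc3cc(O[Si](C)(C)C(C)(C)C)ccc3C2=O)c(O[Si](C)(C)C(C)(C)C)cc1O[Si](C)(C)C(C)(C)C | intermediate
16 | (3R)-3-{5-[(2E)-3,7-dimethylocta-2,6-dien-1-yl]-2,4-dihydroxyphenyl}-7-hydroxychroman-4-one (CNP0142504.1) | CC(C)=CCC/C(C)=C/Cc1cc([C@@H]2COc3cc(O)ccc3C2=O)c(O)cc1O | target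

**Totals**
Total step count: 11.
Longest linear sequence: 9 steps (steps 1, 2, 3, 4, 6, 7, 8, 10, 11).

**Steps most likely to fail**

1. Step 8 (carbene insertion). The insertion into a primary C–H bond in the six-ring mode may be slow. Attack on the methoxy oxygen followed by methyl migration, or carbene dimerisation, may then take over, or the catalyst may discriminate poorly between the two faces of the carbene. The fallback sets C3 by transfer hydrogenation with dynamic kinetic resolution, which is known for isoflavones. It sets out from ketone 10. BCl3 (CH2Cl2, −78 °C) cleaves the methyl ether that is chelated to the ketone and should give 2-[5-bromo-2,4-bis(TBS-oxy)phenyl]-1-[4-(TBS-oxy)-2-hydroxyphenyl]ethan-1-one F1. N,N-Dimethylformamide dimethyl acetal (toluene, 80 °C) adds the C2 carbon and closes ring C to 3-[5-bromo-2,4-bis(TBS-oxy)phenyl]-7-(TBS-oxy)-4H-chromen-4-one F2. Transfer hydrogenation with RuCl[(R,R)-TsDPEN](p-cymene) and HCO2H/Et3N (EtOAc, 40 °C) reduces the C2–C3 double bond and then the ketone while C3 equilibrates. The catalyst enantiomer is the one expected from the usual aryl ketone model to give the 4R carbinol, and the cis preference then fixes 3R, to give (3R,4R)-3-[5-bromo-2,4-bis(TBS-oxy)phenyl]-7-(TBS-oxy)chroman-4-ol F3. Dess–Martin periodinane (CH2Cl2, 0 °C) oxidises C4 back to the ketone without touching C3, and the route is rejoined at 12.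

2. Step 10 (Stille coupling). Oxidative addition at the electron-rich bromide beside a silyloxy group may be slow, the allyl unit may transpose or lose its E geometry on palladium, and C3 may epimerise during prolonged heating. The fallback attaches the geranyl chain before the stereocentre exists. It sets out from ketone 10, which is coupled with stannane 14 (Pd(PPh3)4, toluene, 100 °C) to give 2-{2,4-bis(TBS-oxy)-5-[(2E)-3,7-dimethylocta-2,6-dien-1-yl]phenyl}-1-[4-(TBS-oxy)-2-methoxyphenyl]ethan-1-one F4. At this stage heating does no stereochemical harm and isomers can be removed. Diazo transfer (p-ABSA, DBU, MeCN) gives 2-{2,4-bis(TBS-oxy)-5-[(2E)-3,7-dimethylocta-2,6-dien-1-yl]phenyl}-1-[4-(TBS-oxy)-2-methoxyphenyl]-2-diazoethan-1-one F5. Insertion with Rh2(S-PTTL)4 at high dilution then gives 15 directly, so that only step 11 follows the setting of C3. The meta-placed chain cannot reach the carbene within the molecule, and dilution should suppress intermolecular reaction with the trisubstituted alkenes.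

3. Step 6 (ketone formation). The aryllithium may deprotonate the acidic methylene of the amide instead of adding, and bromine–lithium scrambling between the two arenes may consume it. The fallback replaces acyl substitution by addition to an aldehyde and oxidation. It sets out from amide 5 and silyl ether 7. DIBAL-H (THF, −78 °C) reduces 5 to 2-[5-bromo-2,4-bis(TBS-oxy)phenyl]acetaldehyde F6. Aryllithium 8, made from 7 as in step 6, adds to the aldehyde at −78 °C, a step expected to be much faster than deprotonation or exchange, and gives racemic 2-[5-bromo-2,4-bis(TBS-oxy)phenyl]-1-[4-(TBS-oxy)-2-methoxyphenyl]ethan-1-ol F7. Dess–Martin periodinane (CH2Cl2, rt) oxidises the carbinol, and the route is rejoined at 10.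

**Further compounds**
F1 | step 8 | 2-[5-bromo-2,4-bis(tert-butyldimethylsilyloxy)phenyl]-1-[4-(tert-butyldimethylsilyloxy)-2-hydroxyphenyl]ethan-1-one | Oc1cc(O[Si](C)(C)C(C)(C)C)ccc1C(=O)Cc1cc(Br)c(O[Si](C)(C)C(C)(C)C)cc1O[Si](C)(C)C(C)(C)C
F2 | step 8 | 3-[5-bromo-2,4-bis(tert-butyldimethylsilyloxy)phenyl]-7-(tert-butyldimethylsilyloxy)-4H-chromen-4-one | Brc1cc(C2=COc3cc(O[Si](C)(C)C(C)(C)C)ccc3C2=O)c(O[Si](C)(C)C(C)(C)C)cc1O[Si](C)(C)C(C)(C)C
F3 | step 8 | (3R,4R)-3-[5-bromo-2,4-bis(tert-butyldimethylsilyloxy)phenyl]-7-(tert-butyldimethylsilyloxy)chroman-4-ol | Brc1cc([C@@H]2COc3cc(O[Si](C)(C)C(C)(C)C)ccc3[C@@H]2O)c(O[Si](C)(C)C(C)(C)C)cc1O[Si](C)(C)C(C)(C)C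
F4 | step 10 | 2-{2,4-bis(tert-butyldimethylsilyloxy)-5-[(2E)-3,7-dimethylocta-2,6-dien-1-yl]phenyl}-1-[4-(tert-butyldimethylsilyloxy)-2-methoxyphenyl]ethan-1-one | CC(C)=CCC/C(C)=C/Cc1cc(CC(=O)c2ccc(O[Si](C)(C)C(C)(C)C)cc2OC)c(O[Si](C)(C)C(C)(C)C)cc1O[Si](C)(C)C(C)(C)C
F5 | step 10 | 2-{2,4-bis(tert-butyldimethylsilyloxy)-5-[(2E)-3,7-dimethylocta-2,6-dien-1-yl]phenyl}-1-[4-(tert-butyldimethylsilyloxy)-2-methoxyphenyl]-2-diazoethan-1-one | CC(C)=CCC/C(C)=C/Cc1cc(C(=[N+]=[N-])C(=O)c2ccc(O[Si](C)(C)C(C)(C)C)cc2OC)c(O[Si](C)(C)C(C)(C)C)cc1O[Si](C)(C)C(C)(C)C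
F6 | step 6 | 2-[5-bromo-2,4-bis(tert-butyldimethylsilyloxy)phenyl]acetaldehyde | O=CCc1cc(Br)c(O[Si](C)(C)C(C)(C)C)cc1O[Si](C)(C)C(C)(C)C
F7 | step 6 | 2-[5-bromo-2,4-bis(tert-butyldimethylsilyloxy)phenyl]-1-[4-(tert-butyldimethylsilyloxy)-2-methoxyphenyl]ethan-1-ol (racemic) | COc1cc(O[Si](C)(C)C(C)(C)C)ccc1C(O)Cc1cc(Br)c(O[Si](C)(C)C(C)(C)C)cc1O[Si](C)(C)C(C)(C)C
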